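**Strategy.** The δ-lactone is disconnected across C1–C10 and O–C9: a CH2–CH2–C(=O)–O unit is added to the tetrasubstituted C9=C10 alkene of ring B, where the methyl-bearing carbon C10 and the bicyclo[2.2.2]octane carbon C9 are neighbours. In the key step 5-methylene Meldrum's acid, generated in the flask, should act as a 1-oxadiene in an inverse-demand hetero-Diels–Alder reaction with this alkene, forming both bonds on one face and both stereocentres anti to the C5 substituent; hydrolysis and decarboxylation then unveil the lactone. The precursor is a des-lactone tricycle (cyclohexene ring B fused to the 14-acetoxy-15-oxo bicyclooctane), made from an achiral trione by enzymatic desymmetrisation.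

Key step: step 11

Remark on locants: all atoms carry the locants of the target. C1–C3 is the lactone chain (C3 = carbonyl) and C4 the isopropenyl carbon. Ring B is C5–C10 (C20 = methyl on C10). The bicyclo[2.2.2]octane is C8, C9, C11–C16 (C14 bears the acetate, C15 is the ketone, C16 carries the exocyclic methylene C17). Stereodescriptors refer to these locants.

Assumption: a ketoreductase (or baker's yeast) that reduces the pro-14S carbonyl of trione 7 is found by screening; the required sense is assumed to be that of the yeast reduction of simpler bicyclo[2.2.2]octane-2,6-diones.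

**Route**

Step 1
Reactants: 1 2-(3,5-dimethoxyphenyl)acetic acid
Product: 3 2-(3,5-dioxocyclohexyl)acetic acid, via Birch diene 2 (not isolated)
Conditions: Li, NH3 (l), t-BuOH, THF, −78 °C; then 2 M HCl, THF, 20 °C
Reagents that add atoms: water, O
Why: Birch reduction of the 1,3-dimethoxyarene keeps both methoxy groups on the double bonds of the 1,4-diene, and acid hydrolysis of the two enol ethers should give the 5-substituted cyclohexane-1,3-dione without creating a stereocentre.

Step 2
Reactants: 3 2-(3,5-dioxocyclohexyl)acetic acid; 4 pent-1-en-3-one (ethyl vinyl ketone)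
Product: 5 2-[3,5-dioxo-4-(3-oxopentyl)cyclohexyl]acetic acid
Conditions: H2O, AcOH (cat.), hydroquinone (cat.), 60 °C
Reagents that add atoms: none
Why: Michael addition of the acidic dione carbon (future C8) to the vinyl ketone should form the C7–C8 bond; the stereocentres of 5 are erased in step 3.

Step 3
Reactants: 5 2-[3,5-dioxo-4-(3-oxopentyl)cyclohexyl]acetic acid
Product: 7 achiral trione 5-methyltricyclo[6.2.2.0(1,6)]dodec-5-ene-4,10,12-trione, via enedione acid 6 (not isolated)
Conditions: polyphosphoric acid, 85 °C
Reagents that add atoms: none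
Why: acid-mediated aldol cyclodehydration (second stage of a Robinson annulation) should close ring B, and the extended enol is then C-acylated at C8 by the activated acetic acid side chain (the enol acylation that converts 3-oxocyclohexaneacetic acid into bicyclo[2.2.2]octane-2,6-dione); if acylation comes first, the resulting symmetric trione condenses to the same mirror-symmetric product, which has no stereocentre.

Step 4
Reactants: 7 achiral trione
Product: 8 (8R,12S,14S)-14-hydroxy enedione (C14–OH syn to the C15 carbonyl)
Conditions: ketoreductase, NADP+ (cat.), glucose dehydrogenase, D-glucose, phosphate buffer pH 7, DMSO (5%), 30 °C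
Reagents that add atoms: none
Why: enzymatic desymmetrising reduction of the mirror-symmetric bicyclo[2.2.2]octane-2,6-dione unit (the reaction type of the baker's-yeast reduction of such diones) should select one enantiotopic carbonyl and deliver hydride from the face syn to the C9 bridge, setting C14 as S and thereby C8 and C12, while the hindered tetrasubstituted enone is left alone.

Step 5
Reactants: 8 (8R,12S,14S)-14-hydroxy enedione
Product: 9 (8R,12S,14S)-14-acetoxy enedione
Conditions: Ac2O, pyridine, DMAP (cat.), CH2Cl2, 0 °C
Reagents that add atoms: acetic anhydride, CC(=O)OC(C)=O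
Why: DMAP-catalysed acetylation of the secondary alcohol at 0 °C should outrun retro-aldol opening and installs the acetate of the target with retention at C14.

Step 6
Reactants: 9 (8R,12S,14S)-14-acetoxy enedione
Product: 10 (5S,8R,12S,14S)-allylic alcohol (C5–OH anti to the C14 bridge)
Conditions: (R)-2-methyl-CBS-oxazaborolidine (0.2 equiv), catecholborane, toluene, −78 °C
Reagents that add atoms: none
Why: Corey–Bakshi–Shibata reduction, in which the alkenyl flank C10 is the large group, should give the 5S carbinol under reagent control (ring B itself offers little facial bias), the enone reacting faster with catecholborane at −78 °C than the neopentyl C15 ketone.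

Step 7
Reactants: 10 (5S,8R,12S,14S)-allylic alcohol
Product: 11 (5S,8R,12S,14S)-allylic diethyl phosphate
Conditions: ClP(O)(OEt)2, N-methylimidazole, CH2Cl2, 0 °C
Reagents that add atoms: diethyl chlorophosphate, CCOP(=O)(Cl)OCC
Why: O-phosphorylation activates the allylic alcohol with retention at C5.

Step 8
Reactants: 11 (5S,8R,12S,14S)-allylic diethyl phosphate
Product: 12 (5S,8R,12S,14S)-isopropenyl tricycle
Conditions: isopropenylmagnesium bromide (2.4 equiv), CuBr·SMe2 (1.2 equiv), THF, −78 → −20 °C
Reagents that add atoms: isopropenylmagnesium bromide, C=C(C)[Mg]Br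
Why: copper-mediated allylic substitution with a diorganocuprate should occur anti and at the carbon that carried the phosphate, because the alternative terminus C9 is fully substituted and neopentyl, so inversion at C5 places the isopropenyl group syn to the C14 bridge.

Step 9
Reactants: 12 (5S,8R,12S,14S)-isopropenyl tricycle
Product: 13 (5R,8R,12S,14S)-2-hydroxypropan-2-yl tricycle
Conditions: Co(acac)2 (cat.), PhSiH3, O2 (1 atm), i-PrOH, 20 °C; then PPh3
Reagents that add atoms: dioxygen, O=O
Why: Mukaiyama hydration (hydrogen-atom transfer, Markovnikov) should convert only the 1,1-disubstituted alkene into the tertiary alcohol, masking the isopropenyl group while the tetrasubstituted C9=C10 alkene stays inert.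

Step 10
Reactants: 14 Meldrum's acid (2,2-dimethyl-1,3-dioxane-4,6-dione)
Product: 15 2,2-dimethyl-5-[(phenylsulfanyl)methyl]-1,3-dioxane-4,6-dione
Conditions: aq. HCHO (37%), PhSH, L-proline (cat.), MeCN, 20 °C
Reagents that add atoms: formaldehyde, C=O; benzenethiol, Sc1ccccc1
Why: three-component Knoevenagel condensation and thia-Michael addition should give a storable precursor of the heterodiene.

Step 11
Reactants: 13 (5R,8R,12S,14S)-2-hydroxypropan-2-yl tricycle; 15 2,2-dimethyl-5-[(phenylsulfanyl)methyl]-1,3-dioxane-4,6-dione
Product: 18 (5R,8S,9S,10S,12R,14S)-pyrano[2,3-d][1,3]dioxin-4-one cycloadduct, via sulfoxide 16 (not isolated), via 5-methylene Meldrum's acid 17 (not isolated)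
Conditions: 15 (3 equiv), mCPBA (2.9 equiv), CH2Cl2, −40 °C; then 13, NaHCO3, −40 → 40 °C
Reagents that add atoms: none
Why: Proposed new method: oxidation of 15 gives sulfoxide 16, which loses benzenesulfenic acid to release 5-methylene Meldrum's acid 17, a very electron-poor 1-oxa-1,3-diene (O=C–C=CH2) that should engage the electron-rich tetrasubstituted C9=C10 alkene of 13 in an inverse-electron-demand hetero-Diels–Alder reaction, its CH2 terminus bonding to C10 and its carbonyl oxygen to C9. The closest known reactions are the intramolecular Knoevenagel/hetero-Diels–Alder cycloadditions of alkylidene Meldrum's acids with unactivated trisubstituted alkenes and the intermolecular cycloadditions of 17 with simple olefins; an intermolecular case with both alkene carbons fully substituted has not been shown. The dihydropyran ring closes in one suprafacial, asynchronous [4+2] event with the C1–C10 bond leading, so O9 and C1 are necessarily cis. Both new stereocentres (C9 and C10) are set by approach anti to the pseudo-axial 2-hydroxypropan-2-yl group on the allylic carbon C5. The orientation (CH2 to C10, not C9) should follow from sterics, since C9 is flanked by the quaternary bridgehead C8 whereas C10 carries only a methyl group and a methine. Chemoselectivity is secured by masking the isopropenyl group as the tertiary alcohol and by generating 17 in the absence of free Meldrum's acid, the ene pathway being the expected competitor.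

Step 12
Reactants: 18 cycloadduct
Product: 20 (5R,8S,9S,10S,12R,14S)-lactone alcohol, via carboxy lactone 19 (not isolated)
Conditions: pyridine–H2O (5:1), 95 °C
Reagents that add atoms: water, O
Why: hydrolysis of the dioxinone (ketene acetal) releases acetone and gives the malonic half-lactone 19, which should decarboxylate on heating to the δ-lactone without touching a stereocentre.

Step 13
Reactants: 20 (5R,8S,9S,10S,12R,14S)-lactone alcohol
Product: 21 (5S,8S,9S,10S,12R,14S)-17-nor lactone (crotobarin lacking the C17 methylene)
Conditions: SOCl2, pyridine, CH2Cl2, −30 → 0 °C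
Reagents that add atoms: none
Why: dehydration through the chlorosulfite by an E2-type elimination should remove a readily accessible methyl hydrogen, not the hindered C5–H next to quaternary C10, regenerating the isopropenyl group.

Step 14
Reactants: 21 (5S,8S,9S,10S,12R,14S)-17-nor lactone
Product: 23 crotobarin, via Mannich base 22 (not isolated)
Conditions: LiN(SiMe3)2 (1.05 equiv), THF, −78 °C; Me2N=CH2 iodide (Eschenmoser's salt), −78 → 0 °C; then MeI, CH2Cl2–MeOH, 20 °C; then aq. NaHCO3
Reagents that add atoms: N,N-dimethylmethyleneiminium iodide (Eschenmoser's salt), C=[N+](C)C.[I-]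
Why: the C15 ketone is more acidic than the lactone or acetate and can enolise only toward C16 (C8 is quaternary), so a Mannich reaction of its lithium enolate followed by quaternisation and E1cB elimination should install the exocyclic methylene (α-methylenation).

**Compound list**

1 | 2-(3,5-dimethoxyphenyl)acetic acid | COc1cc(CC(=O)O)cc(OC)c1 | starting material
2 | Birch diene, 2-(3,5-dimethoxycyclohexa-2,5-dien-1-yl)acetic acid | COC1=CC(CC(=O)O)C=C(OC)C1 | intermediate
3 | 2-(3,5-dioxocyclohexyl)acetic acid | O=C(O)CC1CC(=O)CC(=O)C1 | intermediate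
4 | pent-1-en-3-one (ethyl vinyl ketone) | C=CC(=O)CC | starting material
5 | 2-[3,5-dioxo-4-(3-oxopentyl)cyclohexyl]acetic acid (stereoisomer mixture, enolised) | CCC(=O)CCC1C(=O)CC(CC(=O)O)CC1=O | intermediate
6 | enedione acid, 2-(5-methyl-1,6-dioxo-1,2,3,4,6,7,8,8a-octahydronaphthalen-3-yl)acetic acid (racemic, enolised; no stereocentre defined) | CC1=C2CC(CC(=O)O)CC(=O)C2CCC1=O | intermediate
7 | achiral trione, 5-methyltricyclo[6.2.2.0(1,6)]dodec-5-ene-4,10,12-trione (ring B enone fused at C8–C9 to a bicyclo[2.2.2]octane with ketones at C14 and C15) | CC1=C2CC3CC(=O)C2(CCC1=O)C(=O)C3 | intermediate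
8 | (8R,12S,14S)-14-hydroxy enedione, C14–OH syn to the C15 ketone | CC1=C2C[C@H]3C[C@H](O)[C@]2(CCC1=O)C(=O)C3 | intermediate
9 | (8R,12S,14S)-14-acetoxy enedione | CC1=C2C[C@H]3C[C@H](OC(C)=O)[C@]2(CCC1=O)C(=O)C3 | intermediate
10 | (5S,8R,12S,14S)-allylic alcohol, C5–OH anti to the C14 bridge | CC1=C2C[C@H]3C[C@H](OC(C)=O)[C@]2(CC[C@@H]1O)C(=O)C3 | intermediate
11 | (5S,8R,12S,14S)-allylic diethyl phosphate | CC1=C2C[C@H]3C[C@H](OC(C)=O)[C@]2(CC[C@@H]1OP(=O)(OCC)OCC)C(=O)C3 | intermediate
12 | (5S,8R,12S,14S)-isopropenyl tricycle, isopropenyl syn to the C14 bridge | CC1=C2C[C@H]3C[C@H](OC(C)=O)[C@]2(CC[C@H]1C(C)=C)C(=O)C3 | intermediate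
13 | (5R,8R,12S,14S)-2-hydroxypropan-2-yl tricycle | CC1=C2C[C@H]3C[C@H](OC(C)=O)[C@]2(CC[C@H]1C(C)(C)O)C(=O)C3 | intermediate
14 | Meldrum's acid (2,2-dimethyl-1,3-dioxane-4,6-dione) | CC1(C)OC(=O)CC(=O)O1 | starting material
15 | 2,2-dimethyl-5-[(phenylsulfanyl)methyl]-1,3-dioxane-4,6-dione | CC1(C)OC(=O)C(CSc2ccccc2)C(=O)O1 | intermediate
16 | sulfoxide, 2,2-dimethyl-5-[(phenylsulfinyl)methyl]-1,3-dioxane-4,6-dione | CC1(C)OC(=O)C(CS(=O)c2ccccc2)C(=O)O1 | intermediate
17 | 5-methylene Meldrum's acid (2,2-dimethyl-5-methylidene-1,3-dioxane-4,6-dione) | C=C1C(=O)OC(C)(C)OC1=O | intermediate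
18 | (5R,8S,9S,10S,12R,14S)-cycloadduct, dihydropyran fused to the dioxinone (O on C9, CH2 on C10, both anti to the C5 group) | C1C(=O)[C@]23CC[C@@H](C(C)(C)O)[C@]4(C)CC5=C(OC(C)(C)OC5=O)O[C@@]42C[C@H]1C[C@@H]3OC(C)=O | intermediate
19 | carboxy lactone (C2 configuration undefined) | C1C(=O)[C@]23CC[C@@H](C(C)(C)O)[C@]4(C)CC(C(=O)O)C(=O)O[C@@]42C[C@H]1C[C@@H]3OC(C)=O | intermediate
20 | (5R,8S,9S,10S,12R,14S)-lactone alcohol | C1C(=O)[C@]23CC[C@@H](C(C)(C)O)[C@]4(C)CCC(=O)O[C@@]42C[C@H]1C[C@@H]3OC(C)=O | intermediate
21 | (5S,8S,9S,10S,12R,14S)-17-nor lactone | C1C(=O)[C@]23CC[C@@H](C(=C)C)[C@]4(C)CCC(=O)O[C@@]42C[C@H]1C[C@@H]3OC(C)=O | intermediate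
22 | Mannich base, 16-(dimethylaminomethyl) ketone (C16 undefined) | CN(C)CC1C(=O)[C@]23CC[C@@H](C(=C)C)[C@]4(C)CCC(=O)O[C@@]42C[C@H]1C[C@@H]3OC(C)=O | intermediate
23 | crotobarin, (5S,8S,9S,10S,12R,14S) | C=C1C(=O)[C@]23CC[C@@H](C(=C)C)[C@]4(C)CCC(=O)O[C@@]42C[C@H]1C[C@@H]3OC(C)=O | target

**Step count.** Total: 14 steps (13 in the main line plus one reagent preparation, step 10). Longest linear sequence: 13 steps (1–9, 11–14).

**Steps most likely to fail**

1. Step 11 (Proposed new method). The cycloaddition at the hindered tetrasubstituted alkene may be too slow relative to self-consumption of the heterodiene, may divert into the ene manifold, or may take the reversed orientation (CH2 to C9). Fallback by known chemistry, setting out from 13 and returning at 20: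
   - Epoxidation of 13 with mCPBA (NaHCO3, CH2Cl2, 0 °C), anti to the C5 group, should give the 9,10-epoxide F1.
   - Isomerisation with TMSOTf/2,6-lutidine then DBU (HF·pyridine work-up) should ionise the C10–O bond, remote from the C15 carbonyl, and remove a C20 proton to give the tertiary allylic alcohol with exocyclic C10=C20 methylene F2.
   - Hydrogen-atom-transfer Giese addition of the derived C10 radical to methyl acrylate (Fe(acac)3, PhSiH3, EtOH, 60 °C), again anti to the C5 group, should give the hydroxy ester F3.
   - Lactonisation (PPTS, toluene, 80 °C) returns to 20.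
   - In this fallback the C9 oxygen comes from the peracid and the two bonds are made in separate steps.

2. Step 6. Discrimination between the enone carbonyl and the C15 ketone may be insufficient (over-reduction), or reagent control at C5 may erode. Fallback setting out from 9 and returning at 12:
   - Reduction of both carbonyls with excess (R)-2-methyl-CBS-oxazaborolidine/BH3·SMe2 should give the diol F4 (C15 configuration inconsequential).
   - Selective phosphorylation of the less hindered allylic C5 hydroxyl gives the monophosphate F5.
   - The cuprate displacement of step 8 gives the isopropenyl alcohol F6.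
   - Dess–Martin oxidation of the C15 alcohol returns to 12.

3. Step 4. The enzyme may not accept the tricyclic substrate or may show the wrong enantiotopic-group or facial preference. Fallback setting out from 7 and returning at 9:
   - Chelation-controlled mono-reduction with Zn(BH4)2 (Et2O, −20 °C) should give racemic syn-hydroxy ketone, that is 8 together with the enantiomer of 8 F7.
   - Acetylation as in step 5 gives 9 together with the enantiomer of 9 F8.
   - Kinetic resolution by lipase-catalysed hydrolysis (Burkholderia cepacia lipase, pH 7 buffer, MTBE) should cleave the (14R)-acetate F8 back to F7 and leave 9, which is separated and carried on.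

**Further compounds**

F1 | step 11 | 9,10-epoxide of 13, oxygen anti to the C5 group | C1C(=O)[C@]23CC[C@@H](C(C)(C)O)[C@]4(C)O[C@@]42C[C@H]1C[C@@H]3OC(C)=O
F2 | step 11 | tertiary allylic alcohol, C9–OH with exocyclic C10=C20 methylene | C1C(=O)[C@]23CC[C@@H](C(C)(C)O)C(=C)[C@@]2(O)C[C@H]1C[C@@H]3OC(C)=O
F3 | step 11 | hydroxy ester, C10–CH2CH2CO2Me with C9–OH | C1C(=O)[C@]23CC[C@@H](C(C)(C)O)[C@](C)(CCC(=O)OC)[C@@]2(O)C[C@H]1C[C@@H]3OC(C)=O
F4 | step 6 | 5,15-diol, (5S), C15 undefined | C1C(O)[C@]23CC[C@H](O)C(C)=C2C[C@H]1C[C@@H]3OC(C)=O
F5 | step 6 | C5 diethyl phosphate of diol F4 | C1C(O)[C@]23CC[C@H](OP(=O)(OCC)OCC)C(C)=C2C[C@H]1C[C@@H]3OC(C)=O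
F6 | step 6 | isopropenyl C15 alcohol | C1C(O)[C@]23CC[C@@H](C(=C)C)C(C)=C2C[C@H]1C[C@@H]3OC(C)=O
F7 | step 4 | enantiomer of 8 | CC1=C2C[C@@H]3C[C@@H](O)[C@@]2(CCC1=O)C(=O)C3
F8 | step 4 | enantiomer of 9 | CC1=C2C[C@@H]3C[C@@H](OC(C)=O)[C@@]2(CCC1=O)C(=O)C3
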